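(All runs are simulated for an exercise.)

Time soon stops paying in the alpha run. In the alpha run the product gains 1.2 percentage points between 4.00 min and 5.00 min, against a scatter of 0.5 points per reading.

| setting | theta | alpha | flask |
|---|---|---|---|
| electrophile | 0.15 M | 0.15 M | 0.15 M |
| nucleophile | 0.30 M | 0.20 M | 0.300 M |
| free base | 0.15 M | 0.15 M | 0.150 M |
| remark | the very flask that is asked about, followed so far | run made earlier |  |
| time |  |  | 12 min |

- theta (time / min: electrophile / %, product / %): 0.250: 80.6, 18.6; 0.500: 70.4, 30.3; 0.833: 61.8, 38.9; 1.33: 54.2, 45.3; 2.00: 49.6, 51.2; 4.00: 41.5, 59.0
- alpha (time / min: electrophile / %, product / %): 0.833: 71.6, 29.2; 1.50: 63.6, 36.4; 2.50: 57.1, 41.8; 3.00: 56.9, 43.1; 4.00: 54.4, 46.3; 5.00: 52.6, 47.5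

(standard deviation of a reading: 0.5 percentage points)

- the earlier runs do not show how much of nucleophile is bound; that part of a forecast is a guess
- a reading or a percentage of product counts all its forms, free or not

- part of the electrophile that has reacted at 12 min
- share of free nucleophile in free nucleophile and protonated nucleophile together, at 12 min

The bench rule looks at equivalents: the alpha run holds 1.33 nucleophile per electrophile, so by that count the electrophile is the limiting reagent and should be consumed. Yet the alpha run has slowed by its last reading, product 47.5%. The border of the rule is a ratio, the nucleophile toll, meaning the nucleophile charged per product formed at the stall, on the supposition that the stall is a shortage of nucleophile: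

toll = 0.20 M / (0.15 M × 47.5%) = 2.81

That reading is more than the two that one reacting nucleophile and one taking up the acid would cost.

The early end gives a low mark: the theta run, which is this flask, reads 59.0% product at 4.00 min, and the asked time is 3.00 times that. The late end gives a high mark, an estimate that carries the toll read in the alpha run over to this flask:

c ≈ 0.300 M / (toll × 0.15 M) = 71.2%

Joining the two ends at their middle, this reckoning commits to 65.1%, and its guess for fr is small, with no number behind it.

The forecast differs: c 67% (61% to 74%), fr 62% (45% to 85%), with the remark “Nucleophile probably binds somewhat preferentially”.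

The flask gives c 63.4% and fr 6.05%.

    electrophile + nucleophile ⇌ acid set free + product (K = 0.200, k = 0.0630 /M/s)
    nucleophile + acid set free ⇌ protonated nucleophile, settled at all times (K = 22000 /M)
    acid set free + free base ⇌ salt of the base (K = 12.0 /M, k = 4.60 /M/s)
    nucleophile + product ⇌ idle adduct, settled at all times (K = 7.30 /M)
    2 nucleophile → homo dimer (k = 0.0310 /M/s)

In the flask at 12.0 min the nucleophile stands at 2.00% of its charge, less than the free base at 99.2% of its own, with 0.0931 M protonated nucleophile. The toll of this flask comes to 3.15. For the neighbour charged with 0.26 M of electrophile, the alpha toll gives 41.1%, and that flask reaches 44.4%.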